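Everything rests on opening the benzene ring of each tetrahydroisoquinoline (C4a, C5, C6, C7, C8, C8a) into three alkynes. This ring bears only the naphthyl group at C5, oxygen at C8 and the fused piperidine, while C6 and C7 are plain CH, so it equals a nitrogen-tethered 1,7-diyne plus acetylene. One twofold rhodium-catalysed [2+2+2] cycloaddition forms C4a–C8a, C5–C6 and C7–C8 twice, closes two benzene and two piperidine rings, and turns two unhindered aryl–alkyne bonds into the crowded C5–C8' and C5–C1'' axes. Its precursor is a 6',6''-binaphthyl with two N-Cbz (R,R) propargyl/homopropargyl amine chains ending in alkynyl pinacol boronates, the masked C8 phenols.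

Key step: step 18

Assumption: the target SMILES fixes no axial configuration, so the route commits only to the constitution and to the four carbon stereocentres (1R,3R in both isoquinolines); atropisomers at the two outer axes would be separated at 32 or 33.

Locants: compounds 7–15 use naphthol numbering (O-bearing carbon = C1; unit A unprimed, unit B primed). C4 of unit A becomes C8' of the alkaloid, C5' of unit B becomes C1'', and the C2–C2' bond is the 6',6'' axis.

Step 1
Reactants: 1 2-methoxy-4-methylbenzoic acid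
Product: 3 N,N-diethyl-2-methoxy-4-methylbenzamide, via acid chloride 2 (not isolated)
Conditions: SOCl2, cat. DMF, toluene, 70 °C; concentrate; Et2NH (2.5 equiv), CH2Cl2, 0 °C → rt
Reagents that add atoms: thionyl chloride, O=S(Cl)Cl (chlorine of 2); diethylamine, CCNCC
Why: Amide formation through the acyl chloride is routine, and the tertiary diethylamide it installs is both the directing group of step 2 and the internal acylating agent of step 3.

Step 2
Reactants: 3 N,N-diethyl-2-methoxy-4-methylbenzamide
Product: 6 2-allyl-N,N-diethyl-6-methoxy-4-methylbenzamide, via aryllithium 4 (not isolated), via arylmagnesium bromide 5 (not isolated)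
Conditions: s-BuLi, TMEDA, THF, −78 °C; MgBr2·OEt2, −78 → 0 °C; allyl bromide, 0 °C → rt
Reagents that add atoms: sec-butyllithium, [Li]C(C)CC (lithium of 4); magnesium bromide, Br[Mg]Br (MgBr of 5); allyl bromide, C=CCBr
Why: Directed ortho-metalation: the diethylamide is the strongest director present and C6 is its only free ortho carbon (C3 is shielded between OMe and CH3), and transmetalation to magnesium tempers the aryl anion so that allyl bromide is attacked cleanly in an SN2-type allylation.

Step 3
Reactants: 6 2-allyl-N,N-diethyl-6-methoxy-4-methylbenzamide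
Product: 8 8-methoxy-1-(methoxymethoxy)-6-methylnaphthalene, via lithium naphtholate 7 (not isolated)
Conditions: LDA (2.5 equiv), THF, −78 °C → rt; MOMCl (excess, also consumes the lithium amides), 0 °C → rt
Reagents that add atoms: lithium diisopropylamide, CC(C)N([Li])C(C)C (lithium of 7); chloromethyl methyl ether, COCCl
Why: Anionic ring annulation of an o-allylbenzamide: LDA forms the benzylic–allylic anion, its terminal carbon acylates on the neighbouring amide, loss of diethylamide followed by tautomerisation gives the 1-naphtholate, and Williamson-type O-alkylation in the same flask spares the handling of the air-sensitive naphthol.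

Step 4
Reactants: 8 8-methoxy-1-(methoxymethoxy)-6-methylnaphthalene (two molecules)
Product: 10 8,8'-dimethoxy-1,1'-bis(methoxymethoxy)-6,6'-dimethyl-2,2'-binaphthalene, via 2-lithionaphthalene 9 (not isolated)
Conditions: n-BuLi, TMEDA, THF, 0 °C; anhydrous CuCl2 (1.2 equiv), −78 °C → rt
Reagents that add atoms: n-butyllithium, [Li]CCCC (lithium of 9)
Why: Directed ortho-metalation next to the chelating OMOM group (C8 is occupied, C7 is flanked by OMe and CH3) followed by oxidative homocoupling of the aryllithium by divalent copper places the biaryl bond at C2–C2', a position that phenolic oxidative coupling of the free naphthol would not select because its para carbon is open.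

Step 5
Reactants: 10 8,8'-dimethoxy-1,1'-bis(methoxymethoxy)-6,6'-dimethyl-2,2'-binaphthalene
Product: 11 8,8'-dimethoxy-6,6'-dimethyl-[2,2'-binaphthalene]-1,1'-diol
Conditions: conc. HCl (cat.), MeOH–THF, 50 °C, argon
Reagents that add atoms: none
Why: Acid-catalysed acetal cleavage (transacetalisation to methanol) frees both naphthols while the aryl methyl ethers and the biaryl bond are inert.

Step 6
Reactants: 11 8,8'-dimethoxy-6,6'-dimethyl-[2,2'-binaphthalene]-1,1'-diol
Product: 12 1-hydroxy-8,8'-dimethoxy-6,6'-dimethyl-[2,2'-binaphthalen]-1'-yl acetate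
Conditions: Ac2O (1.0 equiv), pyridine, 0 °C
Reagents that add atoms: acetic anhydride, CC(=O)OC(C)=O
Why: Monoacylation of a 2,2'-biaryldiol with one equivalent of anhydride is favoured because the first acetate crowds and hydrogen-bonds the neighbouring hydroxyl, and unreacted diol as well as diacetate (after methanolysis) can be returned to the step.

Step 7
Reactants: 12 1-hydroxy-8,8'-dimethoxy-6,6'-dimethyl-[2,2'-binaphthalen]-1'-yl acetate
Product: 13 4,5'-dibromo-1-hydroxy-8,8'-dimethoxy-6,6'-dimethyl-[2,2'-binaphthalen]-1'-yl acetate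
Conditions: NBS (2.05 equiv, two portions), MeCN, −30 °C → rt, dark, no base
Reagents that add atoms: N-bromosuccinimide, O=C1CCC(=O)N1Br
Why: Electrophilic aromatic bromination steered by the two oxygen states: the free naphthol ring of unit A is attacked first at its only open activated carbon C4 (para to OH), whereas in unit B the acetate switches its own ring off so that the second equivalent goes to C5' (para to OMe, ortho to CH3), the matching C5 of unit A being closed by peri strain against the new C4 bromine.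

Step 8
Reactants: 13 4,5'-dibromo-1-hydroxy-8,8'-dimethoxy-6,6'-dimethyl-[2,2'-binaphthalen]-1'-yl acetate
Product: 15 1,1'-bis(benzyloxy)-4,5'-dibromo-8,8'-dimethoxy-6,6'-dimethyl-2,2'-binaphthalene, via dibromobinaphthol 14 (not isolated)
Conditions: K2CO3 (6 equiv), MeOH–DMF, rt, argon; BnBr (3 equiv), 50 °C
Reagents that add atoms: benzyl bromide, BrCc1ccccc1
Why: Carbonate-mediated methanolysis of the aryl acetate and double Williamson etherification run in one flask under argon, which gives both naphthols the same robust ether that falls in the final hydrogenolysis.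

Step 9
Reactants: 16 (S)-but-3-yn-2-ol
Product: 18 (S)-4-(triisopropylsilyl)but-3-yn-2-ol, via dilithio dianion 17 (not isolated)
Conditions: n-BuLi (2.1 equiv), THF, −78 °C; TIPSCl (1.05 equiv), −78 °C → rt; H2O
Reagents that add atoms: n-butyllithium, [Li]CCCC (lithium of 17); chlorotriisopropylsilane, CC(C)[Si](Cl)(C(C)C)C(C)C
Why: C-silylation of a lithium acetylide: in the O,C-dianion the acetylide carbon is far more reactive toward the bulky chlorosilane than the aggregated secondary alkoxide, the stereocentre is untouched, and TIPS is chosen because it must outlast K2CO3/MeOH in step 14.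

Step 10
Reactants: 18 (S)-4-(triisopropylsilyl)but-3-yn-2-ol
Product: 19 (S)-4-(triisopropylsilyl)but-3-yn-2-yl methanesulfonate
Conditions: MsCl, Et3N, CH2Cl2, −20 → 0 °C
Reagents that add atoms: methanesulfonyl chloride, CS(=O)(=O)Cl
Why: Mesylation takes place at oxygen, so the C–O bond and with it the S configuration stay intact.

Step 11
Reactants: 19 (S)-4-(triisopropylsilyl)but-3-yn-2-yl methanesulfonate; 20 (R)-3-aminobutan-1-ol (2 equiv)
Product: 21 (3R)-3-{[(2R)-4-(triisopropylsilyl)but-3-yn-2-yl]amino}butan-1-ol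
Conditions: K2CO3, MeCN, 60 °C
Reagents that add atoms: none
Why: SN2 displacement of a secondary propargylic sulfonate by a primary amine proceeds with inversion and thereby sets the future C1 as R, the future C3 (R) comes unchanged from the chiral pool, TIPS blocks the SN2' path, and a second alkylation is sterically excluded.

Step 12
Reactants: 21 (3R)-3-{[(2R)-4-(triisopropylsilyl)but-3-yn-2-yl]amino}butan-1-ol
Product: 22 benzyl N-[(2R)-4-hydroxybutan-2-yl]-N-[(2R)-4-(triisopropylsilyl)but-3-yn-2-yl]carbamate
Conditions: CbzCl, NaHCO3, CH2Cl2–H2O, rt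
Reagents that add atoms: benzyl chloroformate, O=C(Cl)OCc1ccccc1
Why: Schotten–Baumann acylation: the amine, though flanked by two secondary carbons, outruns the primary alcohol toward the chloroformate under bicarbonate conditions, CbzCl being more reactive toward such hindered amines than Boc2O, and Cbz is chosen because it survives the HCl quench of step 17 and leaves together with the benzyl ethers in step 20.

Step 13
Reactants: 22 benzyl N-[(2R)-4-hydroxybutan-2-yl]-N-[(2R)-4-(triisopropylsilyl)but-3-yn-2-yl]carbamate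
Product: 23 benzyl N-[(2R)-4-oxobutan-2-yl]-N-[(2R)-4-(triisopropylsilyl)but-3-yn-2-yl]carbamate
Conditions: TEMPO (cat.), PhI(OAc)2, CH2Cl2, rt
Reagents that add atoms: none
Why: TEMPO-catalysed oxidation with PhI(OAc)2 stops at the aldehyde under neutral conditions, and the stereocentre is β to the new carbonyl and therefore not enolisable.

Step 14
Reactants: 23 benzyl N-[(2R)-4-oxobutan-2-yl]-N-[(2R)-4-(triisopropylsilyl)but-3-yn-2-yl]carbamate
Product: 24 benzyl N-[(2R)-pent-4-yn-2-yl]-N-[(2R)-4-(triisopropylsilyl)but-3-yn-2-yl]carbamate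
Conditions: dimethyl (1-diazo-2-oxopropyl)phosphonate, K2CO3, MeOH, 0 °C → rt
Reagents that add atoms: dimethyl (1-diazo-2-oxopropyl)phosphonate, CC(=O)C(=[N+]=[N-])P(=O)(OC)OC
Why: Ohira–Bestmann homologation (Seyferth–Gilbert type) converts the aldehyde into the terminal alkyne with one added carbon under K2CO3/MeOH, conditions that the TIPS-alkyne and the carbamate withstand, so the two alkynes of 24 stay differentiated.

Step 15
Reactants: 15 1,1'-bis(benzyloxy)-4,5'-dibromo-8,8'-dimethoxy-6,6'-dimethyl-2,2'-binaphthalene; 24 benzyl N-[(2R)-pent-4-yn-2-yl]-N-[(2R)-4-(triisopropylsilyl)but-3-yn-2-yl]carbamate (2.4 equiv)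
Product: 25 TIPS-capped binaphthyl bis(diyne): 15 in which each bromine is replaced by the chain –C≡C–CH2–(R)-CH(CH3)–N(Cbz)–(R)-CH(CH3)–C≡C–TIPS
Conditions: PdCl2(PhCN)2 (6 mol %), P(t-Bu)3·HBF4 (12 mol %), CuI (4 mol %), i-Pr2NH, dioxane, 50 °C, degassed
Reagents that add atoms: none
Why: Twofold Sonogashira coupling: the bulky, electron-rich phosphine lets zerovalent palladium insert even into the electron-rich, ortho-methyl-flanked C5'–Br bond, and only the homopropargylic alkyne of 24 can couple because the other one carries TIPS.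

Step 16
Reactants: 25 TIPS-capped binaphthyl bis(diyne)
Product: 26 binaphthyl bis(diyne) with two terminal propargylic alkynes (chains –C≡C–CH2–(R)-CH(CH3)–N(Cbz)–(R)-CH(CH3)–C≡CH)
Conditions: TBAF (2.5 equiv), THF, 0 °C
Reagents that add atoms: none
Why: Fluoride-induced protodesilylation removes both TIPS groups and leaves carbamates, benzyl ethers and internal alkynes alone.

Step 17
Reactants: 26 binaphthyl bis(diyne) with two terminal propargylic alkynes
Product: 29 binaphthyl bis(diyne) bis(alkynyl pinacol boronate) (chains –C≡C–CH2–(R)-CH(CH3)–N(Cbz)–(R)-CH(CH3)–C≡C–Bpin), via dilithium bis(acetylide) 27 (not isolated), via dilithium bis(borate) 28 (not isolated)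
Conditions: n-BuLi (2.05 equiv), THF, −78 °C; i-PrOBpin (2.2 equiv), −78 °C; HCl in Et2O (2.1 equiv), −78 °C → rt; filter under argon, concentrate, use without chromatography
Reagents that add atoms: n-butyllithium, [Li]CCCC (lithium of 27 and 28); 2-isopropoxy-4,4,5,5-tetramethyl-1,3,2-dioxaborolane, CC(C)OB1OC(C)(C)C(C)(C)O1
Why: Borylation of alkynyllithiums: the two terminal alkynes are by far the most acidic C–H bonds and are deprotonated faster than the shielded carbamates can be attacked, the acetylides add to the isopropoxyboronate, and stoichiometric anhydrous HCl collapses the borates to the alkynyl boronates without harming N-Cbz.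

Step 18
Reactants: 29 binaphthyl bis(diyne) bis(alkynyl pinacol boronate); 30 acetylene (two molecules incorporated)
Product: 31 quateraryl bis(8-boryltetrahydroisoquinoline): (1R,3R)-N-Cbz-1,3-dimethyl-8-Bpin-tetrahydroisoquinolin-5-yl groups at C8' and C1'' of the 5',5''-bis(benzyloxy)-4',4''-dimethoxy-2',2''-dimethyl-6',6''-binaphthyl
Conditions: RhCl(PPh3)3 (20 mol %), acetylene (1 atm, acetone-free), degassed dry toluene (0.005 M), 80 °C
Reagents that add atoms: none
Why: Loss of PPh3 from RhCl(PPh3)3 lets monovalent rhodium bind both alkynes of one chain and couple them oxidatively to a trivalent rhodacyclopentadiene, acetylene then coordinates and inserts, and reductive elimination releases the arene and the catalyst, which repeats the cycle on the second chain. The closest known reaction type is the rhodium- or cobalt-catalysed [2+2+2] cycloaddition of nitrogen-tethered diynes with acetylene, established for tetrahydroisoquinolines, for alkynyl boronates and for ortho-substituted biaryls. Each piperidine ring closes in the oxidative coupling (C4a–C8a bond, six-membered ring annulated to the metallacycle), and each benzene ring closes by acetylene insertion and reductive elimination (C5–C6 and C7–C8 bonds). No stereocentre is created: C1 and C3 are sp3 carbons of the tether that take no part and meet neither acid nor base, while the two new axes are biased only by these centres and are left open by the target. The step needs diyne-plus-acetylene selectivity over acetylene trimerisation and over diyne–diyne coupling; the first rests on the chelation-driven metallacycle formation at high dilution, the second on the naphthyl and Bpin end groups, which leave room at rhodium only for the smallest alkyne. The carbamate keeps nitrogen off the metal, and its A(1,3) strain against the two α-methyl groups folds the chain so that both alkynes face the same side.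

Step 19
Reactants: 31 quateraryl bis(8-boryltetrahydroisoquinoline)
Product: 32 quateraryl bis(8-hydroxytetrahydroisoquinoline), N-Cbz, naphthols as benzyl ethers
Conditions: NaBO3·4H2O (6 equiv), THF–H2O, rt
Reagents that add atoms: sodium perborate NaBO3·4H2O, [Na+].[O-]OB=O (phenol oxygen)
Why: Perborate oxidation of the aryl boronates (hydroperoxide addition to boron, 1,2-aryl shift to oxygen, hydrolysis) puts OH exactly where boron sat, and the naphthols are still masked so that no quinoid oxidation of the binaphthyl core can occur.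

Step 20
Reactants: 32 quateraryl bis(8-hydroxytetrahydroisoquinoline), N-Cbz, naphthols as benzyl ethers
Product: 33 CNP0077060.1 (target)
Conditions: H2 (1 atm), 10 % Pd/C, MeOH–EtOAc, rt
Reagents that add atoms: none
Why: Catalytic hydrogenolysis cleaves the two O-benzyl ethers and the two N-Cbz groups (with loss of CO2) in one operation, whereas the endocyclic benzylic C1–N bond of 1-methyltetrahydroisoquinolines persists under such mild conditions, so C1 and C3 keep their R configuration.

Compound list

1 | 2-methoxy-4-methylbenzoic acid | COc1cc(C)ccc1C(=O)O | starting material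
2 | 2-methoxy-4-methylbenzoyl chloride | COc1cc(C)ccc1C(=O)Cl | intermediate
3 | N,N-diethyl-2-methoxy-4-methylbenzamide | CCN(CC)C(=O)c1ccc(C)cc1OC | intermediate
4 | N,N-diethyl-6-lithio-2-methoxy-4-methylbenzamide | CCN(CC)C(=O)c1c([Li])cc(C)cc1OC | intermediate
5 | [2-(diethylcarbamoyl)-3-methoxy-5-methylphenyl]magnesium bromide | CCN(CC)C(=O)c1c([Mg]Br)cc(C)cc1OC | intermediate
6 | 2-allyl-N,N-diethyl-6-methoxy-4-methylbenzamide | CCN(CC)C(=O)c1c(CC=C)cc(C)cc1OC | intermediate
7 | lithium 8-methoxy-6-methylnaphthalen-1-olate | [Li]Oc1cccc2cc(C)cc(OC)c12 | intermediate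
8 | 8-methoxy-1-(methoxymethoxy)-6-methylnaphthalene | COCOc1cccc2cc(C)cc(OC)c12 | intermediate
9 | 2-lithio-8-methoxy-1-(methoxymethoxy)-6-methylnaphthalene | COCOc1c([Li])ccc2cc(C)cc(OC)c12 | intermediate
10 | 8,8'-dimethoxy-1,1'-bis(methoxymethoxy)-6,6'-dimethyl-2,2'-binaphthalene | COCOc1c(-c2ccc3cc(C)cc(OC)c3c2OCOC)ccc2cc(C)cc(OC)c12 | intermediate
11 | 8,8'-dimethoxy-6,6'-dimethyl-[2,2'-binaphthalene]-1,1'-diol | COc1cc(C)cc2ccc(-c3ccc4cc(C)cc(OC)c4c3O)c(O)c12 | intermediate
12 | 1-hydroxy-8,8'-dimethoxy-6,6'-dimethyl-[2,2'-binaphthalen]-1'-yl acetate | COc1cc(C)cc2ccc(-c3ccc4cc(C)cc(OC)c4c3OC(C)=O)c(O)c12 | intermediate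
13 | 4,5'-dibromo-1-hydroxy-8,8'-dimethoxy-6,6'-dimethyl-[2,2'-binaphthalen]-1'-yl acetate | COc1cc(C)cc2c(Br)cc(-c3ccc4c(Br)c(C)cc(OC)c4c3OC(C)=O)c(O)c12 | intermediate
14 | 4,5'-dibromo-8,8'-dimethoxy-6,6'-dimethyl-[2,2'-binaphthalene]-1,1'-diol | COc1cc(C)cc2c(Br)cc(-c3ccc4c(Br)c(C)cc(OC)c4c3O)c(O)c12 | intermediate
15 | 1,1'-bis(benzyloxy)-4,5'-dibromo-8,8'-dimethoxy-6,6'-dimethyl-2,2'-binaphthalene | COc1cc(C)cc2c(Br)cc(-c3ccc4c(Br)c(C)cc(OC)c4c3OCc3ccccc3)c(OCc3ccccc3)c12 | intermediate
16 | (S)-but-3-yn-2-ol | C[C@H](O)C#C | starting material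
17 | O,C-dilithio derivative of (S)-but-3-yn-2-ol | C[C@H](O[Li])C#C[Li] | intermediate
18 | (S)-4-(triisopropylsilyl)but-3-yn-2-ol | C[C@H](O)C#C[Si](C(C)C)(C(C)C)C(C)C | intermediate
19 | (S)-4-(triisopropylsilyl)but-3-yn-2-yl methanesulfonate | C[C@H](OS(C)(=O)=O)C#C[Si](C(C)C)(C(C)C)C(C)C | intermediate
20 | (R)-3-aminobutan-1-ol | C[C@@H](N)CCO | starting material
21 | (3R)-3-{[(2R)-4-(triisopropylsilyl)but-3-yn-2-yl]amino}butan-1-ol | OCC[C@@H](C)N[C@@H](C#C[Si](C(C)C)(C(C)C)C(C)C)C | intermediate
22 | benzyl N-[(2R)-4-hydroxybutan-2-yl]-N-[(2R)-4-(triisopropylsilyl)but-3-yn-2-yl]carbamate | OCC[C@@H](C)N(C(=O)OCc1ccccc1)[C@@H](C#C[Si](C(C)C)(C(C)C)C(C)C)C | intermediate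
23 | benzyl N-[(2R)-4-oxobutan-2-yl]-N-[(2R)-4-(triisopropylsilyl)but-3-yn-2-yl]carbamate | O=CC[C@@H](C)N(C(=O)OCc1ccccc1)[C@@H](C#C[Si](C(C)C)(C(C)C)C(C)C)C | intermediate
24 | benzyl N-[(2R)-pent-4-yn-2-yl]-N-[(2R)-4-(triisopropylsilyl)but-3-yn-2-yl]carbamate | C#CC[C@@H](C)N(C(=O)OCc1ccccc1)[C@@H](C#C[Si](C(C)C)(C(C)C)C(C)C)C | intermediate
25 | TIPS-capped binaphthyl bis(diyne), N-Cbz, O-benzyl, all four centres R | COc1cc(C)cc2c(C#CC[C@@H](C)N(C(=O)OCc3ccccc3)[C@@H](C#C[Si](C(C)C)(C(C)C)C(C)C)C)cc(-c3ccc4c(C#CC[C@@H](C)N(C(=O)OCc5ccccc5)[C@@H](C#C[Si](C(C)C)(C(C)C)C(C)C)C)c(C)cc(OC)c4c3OCc3ccccc3)c(OCc3ccccc3)c12 | intermediate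
26 | binaphthyl bis(diyne) with terminal propargylic alkynes | COc1cc(C)cc2c(C#CC[C@@H](C)N(C(=O)OCc3ccccc3)[C@@H](C#C)C)cc(-c3ccc4c(C#CC[C@@H](C)N(C(=O)OCc5ccccc5)[C@@H](C#C)C)c(C)cc(OC)c4c3OCc3ccccc3)c(OCc3ccccc3)c12 | intermediate
27 | dilithium bis(acetylide) of 26 | COc1cc(C)cc2c(C#CC[C@@H](C)N(C(=O)OCc3ccccc3)[C@@H](C#C[Li])C)cc(-c3ccc4c(C#CC[C@@H](C)N(C(=O)OCc5ccccc5)[C@@H](C#C[Li])C)c(C)cc(OC)c4c3OCc3ccccc3)c(OCc3ccccc3)c12 | intermediate
28 | dilithium bis(alkynyl isopropoxy pinacol borate) | COc1cc(C)cc2c(C#CC[C@@H](C)N(C(=O)OCc3ccccc3)[C@@H](C#C[B-]3(OC(C)C)OC(C)(C)C(C)(C)O3)C)cc(-c3ccc4c(C#CC[C@@H](C)N(C(=O)OCc5ccccc5)[C@@H](C#C[B-]5(OC(C)C)OC(C)(C)C(C)(C)O5)C)c(C)cc(OC)c4c3OCc3ccccc3)c(OCc3ccccc3)c12.[Li+].[Li+] | intermediate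
29 | binaphthyl bis(diyne) bis(alkynyl pinacol boronate), precursor of the key step | COc1cc(C)cc2c(C#CC[C@@H](C)N(C(=O)OCc3ccccc3)[C@@H](C#CB3OC(C)(C)C(C)(C)O3)C)cc(-c3ccc4c(C#CC[C@@H](C)N(C(=O)OCc5ccccc5)[C@@H](C#CB5OC(C)(C)C(C)(C)O5)C)c(C)cc(OC)c4c3OCc3ccccc3)c(OCc3ccccc3)c12 | intermediate
30 | acetylene | C#C | starting material
31 | quateraryl bis[(1R,3R)-N-Cbz-8-Bpin-1,3-dimethyltetrahydroisoquinoline], product of the key step | COc1cc(C)cc2c(-c3ccc(B4OC(C)(C)C(C)(C)O4)c4c3C[C@@H](C)N(C(=O)OCc3ccccc3)[C@@H]4C)cc(-c3ccc4c(-c5ccc(B6OC(C)(C)C(C)(C)O6)c6c5C[C@@H](C)N(C(=O)OCc5ccccc5)[C@@H]6C)c(C)cc(OC)c4c3OCc3ccccc3)c(OCc3ccccc3)c12 | intermediate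
32 | quateraryl bis[(1R,3R)-N-Cbz-8-hydroxy-1,3-dimethyltetrahydroisoquinoline], naphthols as benzyl ethers | COc1cc(C)cc2c(-c3ccc(O)c4c3C[C@@H](C)N(C(=O)OCc3ccccc3)[C@@H]4C)cc(-c3ccc4c(-c5ccc(O)c6c5C[C@@H](C)N(C(=O)OCc5ccccc5)[C@@H]6C)c(C)cc(OC)c4c3OCc3ccccc3)c(OCc3ccccc3)c12 | intermediate
33 | CNP0077060.1 | COc1cc(C)cc2c(-c3ccc(O)c4c3C[C@@H](C)N[C@@H]4C)cc(-c3ccc4c(-c5ccc(O)c6c5C[C@@H](C)N[C@@H]6C)c(C)cc(OC)c4c3O)c(O)c12 | target

Total step count: 20. Longest linear sequence: 14 (steps 1–8 and 15–20). The tether branch (steps 9–14) joins at step 15.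

Steps most likely to fail

Step 18 (key step). Oxidative coupling of two end-capped alkynes across a four-atom tether may be slow. Acetylene oligomerisation could then consume the catalyst, only one chain might react, or the C(sp)–B bonds could be lost by protodeborylation or transmetalation at the reaction temperature. Fallback: boron is taken out of the cycloaddition and brought in afterwards by cross-coupling. It sets out from 26 by way of its dilithium salt 27, which is quenched with I2 (THF, −78 °C) to give the binaphthyl bis(1-iodoalkyne) F1. Iodoalkyne-terminated diynes are known partners of acetylene under Cp*RuCl(cod) (1,2-dichloroethane, acetylene 1 atm, rt), which should give the quateraryl bis(8-iodotetrahydroisoquinoline) F2. Miyaura borylation (PdCl2(dppf), B2pin2, KOAc, dioxane, 80 °C) comes back to the route at 31.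

Step 7. The second equivalent of NBS may attack the still free bromonaphthol ring (ipso bromination with dearomatisation, or oxidation). Acetyl migration between the two neighbouring oxygens would also erase the electronic difference between the halves. Fallback: the two brominations are separated and the naphthol is capped between them. It sets out from 12. NBS (1.0 equiv, MeCN, −30 °C) gives the C4 monobromide monoacetate F3, and Ac2O/pyridine/DMAP gives the monobromide diacetate F4, after which acyl migration has no consequence. A second NBS bromination (MeCN, rt) goes para to OMe in the unbrominated half to give the dibromide diacetate F5. Methanolysis under the conditions of step 8 comes back to the route at 14 and hence 15.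

Step 11. Substitution at the secondary propargylic carbon by an α-branched amine may be slow, so that elimination to the enyne competes. Partial ionisation of the mesylate would erode the configuration at C1. Fallback: the C1–N bond is made by a Fukuyama–Mitsunobu reaction on the alcohol instead of by amine alkylation. It sets out from 20 and 18. Compound 20 is N-sulfonylated (2-nitrobenzenesulfonyl chloride, NaHCO3, CH2Cl2–H2O) to the nosylamide alcohol F6, oxidised (TEMPO, PhI(OAc)2) to the nosylamide aldehyde F7, and homologated (Ohira–Bestmann reagent, K2CO3, MeOH) to the nosylamide alkyne F8. Mitsunobu coupling with 18 (PPh3, DIAD, toluene, 0 °C → rt, inversion at the carbinol carbon) gives the fully substituted nosylamide F9. Thiophenol/K2CO3 in MeCN releases the secondary amine diyne F10, and CbzCl as in step 12 comes back to the route at 24.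

Further compounds

F1 | step 18 | binaphthyl bis(diyne) bis(1-iodoalkyne) | COc1cc(C)cc2c(C#CC[C@@H](C)N(C(=O)OCc3ccccc3)[C@@H](C#CI)C)cc(-c3ccc4c(C#CC[C@@H](C)N(C(=O)OCc5ccccc5)[C@@H](C#CI)C)c(C)cc(OC)c4c3OCc3ccccc3)c(OCc3ccccc3)c12
F2 | step 18 | quateraryl bis[(1R,3R)-N-Cbz-8-iodo-1,3-dimethyltetrahydroisoquinoline] | COc1cc(C)cc2c(-c3ccc(I)c4c3C[C@@H](C)N(C(=O)OCc3ccccc3)[C@@H]4C)cc(-c3ccc4c(-c5ccc(I)c6c5C[C@@H](C)N(C(=O)OCc5ccccc5)[C@@H]6C)c(C)cc(OC)c4c3OCc3ccccc3)c(OCc3ccccc3)c12
F3 | step 7 | 4-bromo-1-hydroxy-8,8'-dimethoxy-6,6'-dimethyl-[2,2'-binaphthalen]-1'-yl acetate | COc1cc(C)cc2c(Br)cc(-c3ccc4cc(C)cc(OC)c4c3OC(C)=O)c(O)c12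
F4 | step 7 | 4-bromo-8,8'-dimethoxy-6,6'-dimethyl-[2,2'-binaphthalene]-1,1'-diyl diacetate | COc1cc(C)cc2c(Br)cc(-c3ccc4cc(C)cc(OC)c4c3OC(C)=O)c(OC(C)=O)c12
F5 | step 7 | 4,5'-dibromo-8,8'-dimethoxy-6,6'-dimethyl-[2,2'-binaphthalene]-1,1'-diyl diacetate | COc1cc(C)cc2c(Br)cc(-c3ccc4c(Br)c(C)cc(OC)c4c3OC(C)=O)c(OC(C)=O)c12
F6 | step 11 | N-[(2R)-4-hydroxybutan-2-yl]-2-nitrobenzenesulfonamide | OCC[C@@H](C)NS(=O)(=O)c1ccccc1[N+](=O)[O-]
F7 | step 11 | 2-nitro-N-[(2R)-4-oxobutan-2-yl]benzenesulfonamide | O=CC[C@@H](C)NS(=O)(=O)c1ccccc1[N+](=O)[O-]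
F8 | step 11 | 2-nitro-N-[(2R)-pent-4-yn-2-yl]benzenesulfonamide | C#CC[C@@H](C)NS(=O)(=O)c1ccccc1[N+](=O)[O-]
F9 | step 11 | 2-nitro-N-[(2R)-pent-4-yn-2-yl]-N-[(2R)-4-(triisopropylsilyl)but-3-yn-2-yl]benzenesulfonamide | C#CC[C@@H](C)N(S(=O)(=O)c1ccccc1[N+](=O)[O-])[C@@H](C#C[Si](C(C)C)(C(C)C)C(C)C)C
F10 | step 11 | (2R)-N-[(2R)-4-(triisopropylsilyl)but-3-yn-2-yl]pent-4-yn-2-amine | C#CC[C@@H](C)N[C@@H](C#C[Si](C(C)C)(C(C)C)C(C)C)C
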